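**Plan**

1. Numbering follows the target decalin. Ring A is C1–C5/C10 (C4 carries the methylene, C5 is quaternary). Ring B is C5–C10 (C8 is the CHMe, C9 is quaternary). C11 is the ArCH2 on C9.
2. Retrosynthesis: quinone ⇒ tetramethoxyarene; C4=CH2 ⇒ C4 ketone; 9-methyl ⇒ 9-carboxyl with a C6=C7 alkene. The C8–C9 bond of ring B is then cut by a retro-[3,3] shift to a cis-fused δ-lactone (O joins C6 to the carboxyl carbon) that carries an (E)-propenyl group on C6 and ArCH2 on C9. The lactone is cut at C9–C11 (enolate alkylation) and traced through ozonolysis to a Diels–Alder adduct (C5–C6 and C9–C10).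
3. Forward: ring A comes with 2-methylcyclohexenone. A Diels–Alder reaction adds a sacrificial cyclohexene, which is cleaved and re-closed as the temporary lactone ring. The arene is attached, ring B closes by contraction of the lactone, and the quinone is unveiled last.
4. Enabling feature: quaternary C9 bears a one-carbon branch (9-Me) that can be a carboxyl, its neighbour C8 is a methyl-bearing methine, and C6–C7 are plain CH2. A lactone enolate at C9 and an allyl unit O–C6–C7=C8 therefore sit 1,5 to each other across the C5–C10 ring fusion. The lactone C–O bond is not in the target.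
5. Stereochemistry: the catalyst-controlled endo Diels–Alder sets C5, C10 and the temporary C6 carbinol. C6 relays its configuration to C9 and C8 through the ring-enforced boat transition state and the E alkene. No stereocentre is epimerisable afterwards.

Key step: step 10

Assumption: the (S)-configured oxazaborolidine–AlBr3 complex of step 2 is taken to expose the enone face that leads to adduct 4 as drawn; should the sense of induction be opposite, the (R)-catalyst is used.

**Route**

Step 1
Reactants: 1 (E)-but-2-enal
Product: 2 (E)-1-(triisopropylsilyloxy)buta-1,3-diene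
Conditions: iPr3SiOTf, Et3N, Et2O, 0 to 23 °C
Reagents that add atoms: triisopropylsilyl trifluoromethanesulfonate, CC(C)[Si](C(C)C)(C(C)C)OS(=O)(=O)C(F)(F)F
Why: O-silylation of the enal and γ-deprotonation by the amine (soft enolisation to a silyl dienol ether) should give the 1-silyloxydiene mainly as the E isomer, the only one that can reach the s-cis conformer needed in step 2.

Step 2
Reactants: 2 (E)-1-(triisopropylsilyloxy)buta-1,3-diene; 3 2-methylcyclohex-2-en-1-one
Product: 4 (4aS,8R,8aS)-8a-methyl-8-(triisopropylsilyloxy)-3,4,4a,5,8,8a-hexahydronaphthalen-1(2H)-one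
Conditions: AlBr3-activated (3aS)-1-(2-methylphenyl)-3,3-diphenyltetrahydro-1H,3H-pyrrolo[1,2-c][1,3,2]oxazaborole (20 mol %), CH2Cl2, −78 to −40 °C
Reagents that add atoms: none
Why: Proposed new method: coordination of the chiral boron Lewis acid to the enone carbonyl lowers the dienophile LUMO and blocks one face; the unsubstituted diene terminus bonds to the β-carbon C10 and the silyloxy-bearing terminus to the α-carbon C5 (ortho rule), the carbonyl sits endo so the OSi group on C6 ends cis to C4 and trans to the angular methyl, and the ring of the dienophile makes 5-Me and H10 cis, so C5, C10 and C6 are set together; the closest known reaction types are the oxazaborolidine–AlBr3-catalysed enantioselective Diels–Alder additions of silyloxydienes to cyclohex-2-enone and the AlBr3/AlMe3-promoted racemic additions of silyloxydienes to 2-methylcyclohex-2-enone, the new element being face-selective catalysis on an enone without an α-hydrogen.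

Step 3
Reactants: 4 Diels–Alder adduct
Product: 5 ethylene ketal of 4, (4a'S,8'R,8a'S)-8a'-methyl-8'-(triisopropylsilyloxy)-3',4',4a',5',8',8a'-hexahydro-2'H-spiro[1,3-dioxolane-2,1'-naphthalene]
Conditions: Me3SiOCH2CH2OSiMe3, Me3SiOTf (5 mol %), CH2Cl2, −78 to −20 °C
Reagents that add atoms: 1,2-bis(trimethylsilyloxy)ethane, C[Si](C)(C)OCCO[Si](C)(C)C
Why: Aprotic silyl-triflate-catalysed ketalisation should mask the hindered C4 ketone without ionising the allylic silyl ether, which removes the retro-aldol path and the enolisable ketone from all later steps.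

Step 4
Reactants: 5 ketal
Product: 7 methyl 2-{(6S,7S)-6-methyl-6-[(1S)-2-oxo-1-(triisopropylsilyloxy)ethyl]-1,4-dioxaspiro[4.5]decan-7-yl}acetate, via methoxy hydroperoxide 6 (not isolated)
Conditions: O3, CH2Cl2/MeOH 5:1, NaHCO3, −78 °C; then Ac2O, Et3N, CH2Cl2, 0 °C
Reagents that add atoms: ozone, O=[O+][O-]; methanol, CO
Why: In this unsymmetrical ozonolysis the primary ozonide should fragment so that the carbonyl oxide forms on the alkene carbon remote from the electron-withdrawing allylic OSi group, methanol traps it as hydroperoxide 6 and acetylation–elimination turns that terminus into the methyl ester while C7 is left as the aldehyde (Criegee mechanism with dehydrative work-up).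

Step 5
Reactants: 7 aldehyde ester
Product: 8 methyl 2-{(6S,7S)-6-methyl-6-[(1R,2E)-1-(triisopropylsilyloxy)but-2-en-1-yl]-1,4-dioxaspiro[4.5]decan-7-yl}acetate
Conditions: CrCl2, CH3CHI2, THF, 23 °C
Reagents that add atoms: 1,1-diiodoethane, CC(I)I
Why: Takai–Utimoto ethylidenation through a geminal dichromium reagent should give the (E)-propenyl group under non-basic conditions that leave the α-silyloxy stereocentre, the ester and the ketal untouched.

Step 6
Reactants: 8 (E)-propenyl ester
Product: 10 (1R,4aS,8aS)-8,8-(ethylenedioxy)-8a-methyl-1-[(E)-prop-1-en-1-yl]-1,4,4a,5,6,7,8,8a-octahydro-3H-isochromen-3-one (δ-lactone; propenyl, 8a-methyl and H4a all cis), via hydroxy ester 9 (not isolated)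
Conditions: Bu4NF, THF, 50 °C; NH4Cl(aq)
Reagents that add atoms: none
Why: Fluoride desilylation frees the C6 alkoxide, which should close on the methyl ester by 6-exo-trig lactonisation to the cis-fused δ-lactone.

Step 7
Reactants: 11 1,2,4,5-tetramethoxybenzene
Product: 13 (2,3,5,6-tetramethoxyphenyl)methanol, via aryllithium 12 (not isolated)
Conditions: n-BuLi, TMEDA, THF, 0 °C; (CH2O)n, 0 to 23 °C; NH4Cl(aq)
Reagents that add atoms: formaldehyde (as paraformaldehyde), C=O; n-butyllithium, [Li]CCCC (supplies only the lithium of intermediate 12)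
Why: Directed ortho-lithiation at the position flanked by two methoxy groups followed by hydroxymethylation should give the benzylic alcohol.

Step 8
Reactants: 13 benzylic alcohol
Product: 14 3-(bromomethyl)-1,2,4,5-tetramethoxybenzene
Conditions: PBr3, Et2O, 0 °C
Reagents that add atoms: phosphorus tribromide, BrP(Br)Br
Why: Bromination of an electron-rich benzylic alcohol through its phosphite ester is a standard substitution.

Step 9
Reactants: 10 lactone; 14 benzylic bromide
Product: 16 (1R,4aS,8aS)-8,8-(ethylenedioxy)-8a-methyl-1-[(E)-prop-1-en-1-yl]-4-(2,3,5,6-tetramethoxybenzyl)-1,4,4a,5,6,7,8,8a-octahydro-3H-isochromen-3-one (either C4 epimer), via lithium enolate 15 (not isolated)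
Conditions: LiN(iPr)2, THF, −78 °C; 14, DMPU, −78 to −30 °C
Reagents that add atoms: lithium diisopropylamide, [Li]N(C(C)C)C(C)C (supplies only the lithium of intermediate 15)
Why: Lactone enolate alkylation (SN2 at the benzylic bromide) should attach C11 and the arene; the configuration of the new centre is irrelevant because it is planarised in step 10.

Step 10
Reactants: 16 benzylated lactone
Product: 20 acid: 4,4-(ethylenedioxy)-5,8-dimethyl-9-(2,3,5,6-tetramethoxybenzyl)-decal-6-ene-9-carboxylic acid, configured at C5, C8, C9 and C10 as in the target (CO2H in the place of the 9-methyl), via lithium enolate 17 (not isolated), via silyl ketene acetal 18 (not isolated), via trimethylsilyl ester 19 (not isolated)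
Conditions: LiN(iPr)2, THF, −78 °C; Me3SiCl/Et3N, −78 to 23 °C; toluene, 110 °C; then H2O, THF, 23 °C
Reagents that add atoms: lithium diisopropylamide, [Li]N(C(C)C)C(C)C (supplies only the lithium of intermediate 17); chlorotrimethylsilane, C[Si](C)(C)Cl (supplies only the Me3Si group of intermediates 18 and 19)
Why: Deprotonation at C9 and O-silylation give the cyclic silyl ketene acetal 18, in which C9=C(OSiMe3)–O–C6–C7=C8 is a 1,5-diene, and heating drives a concerted suprafacial [3,3] shift that breaks the lactone O–C6 bond and forms C8–C9 (silyl ester 19, hydrolysed to 20). The closest known reaction type is the Ireland–Claisen ring contraction of 6-alkenyl δ-lactone silyl ketene acetals to cyclohex-3-enecarboxylic acids. Ring B closes as a six-membered carbocycle by ring contraction: C6 and C9 are already tied through the C5–C10 bond, so the six reacting atoms can meet only in a boat (a bicyclo[2.2.2]octene-like transition state), and the new C6=C7 bond ends inside the ring. C9 is controlled by C6: the propenyl group lies on the lactone face that carries 5-Me and H10, C8 is delivered to that face of the planar ketene acetal, and the carboxyl (the future 9-methyl) therefore ends cis to C1 and C4 and the benzyl group cis to H10. C8 is controlled by the E geometry of the alkene, which in the boat points its methyl towards the lactone bridge and so places it cis to the carboxyl, that is cis to the future 9-methyl. The step needs O- over C-silylation of a tetrasubstituted enolate and a single transition-state geometry; the substrate secures this because the enolate geometry is fixed by the ring, a chair is geometrically impossible, and the E-methyl and the ring A carbons point away from each other in the boat.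

Step 11
Reactants: 20 acid
Product: 21 primary alcohol (9-CH2OH in place of 9-CO2H; otherwise as 20)
Conditions: LiAlH4, THF, 66 °C; NaOH(aq) work-up
Reagents that add atoms: none
Why: Hydride reduction of the hindered neopentyl carboxylic acid should give the alcohol; ketal, alkene and aryl ethers are inert.

Step 12
Reactants: 21 alcohol
Product: 22 aldehyde (9-CHO; otherwise as 20)
Conditions: Dess–Martin periodinane, NaHCO3, CH2Cl2, 23 °C
Reagents that add atoms: none
Why: Dess–Martin oxidation under buffered conditions should give the non-enolisable neopentyl aldehyde without touching the ketal.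

Step 13
Reactants: 22 aldehyde
Product: 24 4,4-(ethylenedioxy)-5,8,9-trimethyl-9-(2,3,5,6-tetramethoxybenzyl)-decal-6-ene, configured as in the target, via hydrazone 23 (not isolated)
Conditions: N2H4·H2O, KOH, diethylene glycol, 130 then 200 °C
Reagents that add atoms: hydrazine, NN (supplies only the two nitrogen atoms of intermediate 23)
Why: Wolff–Kishner reduction (hydrazone, base-induced loss of N2) should turn the carboxyl-derived carbon into the 9-methyl; ketal, isolated alkene and aryl methyl ethers tolerate the base.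

Step 14
Reactants: 24 alkene ketal
Product: 26 (4aS,5R,6S,8aR)-5,6,8a-trimethyl-5-(2,3,5,6-tetramethoxybenzyl)octahydronaphthalen-1(2H)-one (C4 ketone of the target skeleton), via saturated ketal 25 (not isolated)
Conditions: H2 (1 atm), Pd/C, EtOAc, 23 °C; then 2 M HCl, THF, 40 °C
Reagents that add atoms: water, O
Why: Catalytic hydrogenation of the cis-disubstituted C6=C7 bond (no new stereocentre, no benzylic heteroatom to cleave) followed by acid hydrolysis of the dioxolane should give the ketone.

Step 15
Reactants: 26 ketone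
Product: 27 3-{[(1R,2S,4aR,8aS)-1,2,4a-trimethyl-5-methylidenedecahydronaphthalen-1-yl]methyl}-1,2,4,5-tetramethoxybenzene
Conditions: Ph3PCH3Br, KOtBu, toluene, 90 °C
Reagents that add atoms: methyltriphenylphosphonium bromide, C[P+](c1ccccc1)(c1ccccc1)c1ccccc1.[Br-]
Why: Wittig methylenation with the unhindered methylene ylide at elevated temperature should convert the ketone next to the quaternary C5 into the exocyclic alkene.

Step 16
Reactants: 27 tetramethoxyarene
Product: 28 3-{[(1R,2S,4aR,8aS)-1,2,4a-trimethyl-5-methylidenedecahydronaphthalen-1-yl]methyl}-2,5-dimethoxycyclohexa-2,5-diene-1,4-dione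
Conditions: (NH4)2Ce(NO3)6, MeCN/H2O, 0 °C
Reagents that add atoms: water, O
Why: Oxidative demethylation of the para-dimethoxy pair by tetravalent cerium (arene radical cation, water addition, loss of methanol) should give the 2,5-dimethoxyquinone; either para pair leads to the same quinone and the alkene is not oxidised.

Step 17
Reactants: 28 dimethoxyquinone
Product: 29 target, 3-{[(1R,2S,4aR,8aS)-1,2,4a-trimethyl-5-methylidenedecahydronaphthalen-1-yl]methyl}-2-hydroxy-5-methoxycyclohexa-2,5-diene-1,4-dione
Conditions: KOH, MeOH/H2O, 23 °C; then HCl(aq)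
Reagents that add atoms: potassium hydroxide, [K+].[OH-]
Why: Addition–elimination of hydroxide at the vinylogous ester carbon next to the alkyl group should give the hydroxy methoxy quinone, because that methoxy group is twisted out of conjugation and the product is the stabilised 2-hydroxy-3-alkylquinone anion; this is a regioselective vinylogous ester hydrolysis.

**Compound list**

1 | (E)-but-2-enal | C/C=C/C=O | starting material
2 | (E)-1-(triisopropylsilyloxy)buta-1,3-diene | C=C/C=C/O[Si](C(C)C)(C(C)C)C(C)C | intermediate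
3 | 2-methylcyclohex-2-en-1-one | CC1=CCCCC1=O | starting material
4 | (4aS,8R,8aS)-8a-methyl-8-(triisopropylsilyloxy)-3,4,4a,5,8,8a-hexahydronaphthalen-1(2H)-one | O=C1CCC[C@H]2CC=C[C@@H](O[Si](C(C)C)(C(C)C)C(C)C)[C@@]12C | intermediate
5 | ethylene ketal of 4 | O1CCOC12CCC[C@H]3CC=C[C@@H](O[Si](C(C)C)(C(C)C)C(C)C)[C@@]23C | intermediate
6 | (2S)-2-[(6S,7S)-7-(2-hydroperoxy-2-methoxyethyl)-6-methyl-1,4-dioxaspiro[4.5]decan-6-yl]-2-(triisopropylsilyloxy)acetaldehyde (hemiperacetal carbon undefined) | O1CCOC12CCC[C@@H](CC(OC)OO)[C@@]2(C)[C@H](O[Si](C(C)C)(C(C)C)C(C)C)C=O | intermediate (not isolated)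
7 | methyl 2-{(6S,7S)-6-methyl-6-[(1S)-2-oxo-1-(triisopropylsilyloxy)ethyl]-1,4-dioxaspiro[4.5]decan-7-yl}acetate | O1CCOC12CCC[C@@H](CC(=O)OC)[C@@]2(C)[C@H](O[Si](C(C)C)(C(C)C)C(C)C)C=O | intermediate
8 | methyl 2-{(6S,7S)-6-methyl-6-[(1R,2E)-1-(triisopropylsilyloxy)but-2-en-1-yl]-1,4-dioxaspiro[4.5]decan-7-yl}acetate | O1CCOC12CCC[C@@H](CC(=O)OC)[C@@]2(C)[C@H](O[Si](C(C)C)(C(C)C)C(C)C)/C=C/C | intermediate
9 | methyl 2-{(6S,7S)-6-[(1R,2E)-1-hydroxybut-2-en-1-yl]-6-methyl-1,4-dioxaspiro[4.5]decan-7-yl}acetate | O1CCOC12CCC[C@@H](CC(=O)OC)[C@@]2(C)[C@H](O)/C=C/C | intermediate (not isolated)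
10 | (1R,4aS,8aS)-8,8-(ethylenedioxy)-8a-methyl-1-[(E)-prop-1-en-1-yl]-1,4,4a,5,6,7,8,8a-octahydro-3H-isochromen-3-one | O1CCOC12CCC[C@H]3CC(=O)O[C@H](/C=C/C)[C@@]23C | intermediate
11 | 1,2,4,5-tetramethoxybenzene | COc1cc(OC)c(OC)cc1OC | starting material
12 | (2,3,5,6-tetramethoxyphenyl)lithium | [Li]c1c(OC)c(OC)cc(OC)c1OC | intermediate (not isolated)
13 | (2,3,5,6-tetramethoxyphenyl)methanol | OCc1c(OC)c(OC)cc(OC)c1OC | intermediate
14 | 3-(bromomethyl)-1,2,4,5-tetramethoxybenzene | BrCc1c(OC)c(OC)cc(OC)c1OC | intermediate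
15 | lithium enolate of lactone 10 | O1CCOC12CCC[C@H]3C=C(O[Li])O[C@H](/C=C/C)[C@@]23C | intermediate (not isolated)
16 | 4-(2,3,5,6-tetramethoxybenzyl) derivative of lactone 10 (benzyl-bearing carbon undefined; both epimers converge in step 10) | O1CCOC12CCC[C@H]3C(Cc4c(OC)c(OC)cc(OC)c4OC)C(=O)O[C@H](/C=C/C)[C@@]23C | intermediate
17 | lithium enolate of lactone 16 | O1CCOC12CCC[C@H]3C(Cc4c(OC)c(OC)cc(OC)c4OC)=C(O[Li])O[C@H](/C=C/C)[C@@]23C | intermediate (not isolated)
18 | cyclic trimethylsilyl ketene acetal of lactone 16 | O1CCOC12CCC[C@H]3C(Cc4c(OC)c(OC)cc(OC)c4OC)=C(O[Si](C)(C)C)O[C@H](/C=C/C)[C@@]23C | intermediate (not isolated)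
19 | trimethylsilyl ester of acid 20 | O1CCOC12CCC[C@H]3[C@](C(=O)O[Si](C)(C)C)(Cc4c(OC)c(OC)cc(OC)c4OC)[C@@H](C)C=C[C@@]23C | intermediate (not isolated)
20 | 4,4-(ethylenedioxy)-5,8-dimethyl-9-(2,3,5,6-tetramethoxybenzyl)-decal-6-ene-9-carboxylic acid, target configuration at C5, C8, C9, C10 | O1CCOC12CCC[C@H]3[C@](C(=O)O)(Cc4c(OC)c(OC)cc(OC)c4OC)[C@@H](C)C=C[C@@]23C | intermediate
21 | 9-hydroxymethyl analogue of 20 | O1CCOC12CCC[C@H]3[C@](CO)(Cc4c(OC)c(OC)cc(OC)c4OC)[C@@H](C)C=C[C@@]23C | intermediate
22 | 9-formyl analogue of 20 | O1CCOC12CCC[C@H]3[C@](C=O)(Cc4c(OC)c(OC)cc(OC)c4OC)[C@@H](C)C=C[C@@]23C | intermediate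
23 | hydrazone of aldehyde 22 | O1CCOC12CCC[C@H]3[C@](C=NN)(Cc4c(OC)c(OC)cc(OC)c4OC)[C@@H](C)C=C[C@@]23C | intermediate (not isolated)
24 | 4,4-(ethylenedioxy)-5,8,9-trimethyl-9-(2,3,5,6-tetramethoxybenzyl)-decal-6-ene, target configuration | O1CCOC12CCC[C@H]3[C@](C)(Cc4c(OC)c(OC)cc(OC)c4OC)[C@@H](C)C=C[C@@]23C | intermediate
25 | 6,7-dihydro derivative of 24 (saturated ketal) | O1CCOC12CCC[C@H]3[C@](C)(Cc4c(OC)c(OC)cc(OC)c4OC)[C@@H](C)CC[C@@]23C | intermediate (not isolated)
26 | (4aS,5R,6S,8aR)-5,6,8a-trimethyl-5-(2,3,5,6-tetramethoxybenzyl)octahydronaphthalen-1(2H)-one | O=C1CCC[C@H]2[C@](C)(Cc3c(OC)c(OC)cc(OC)c3OC)[C@@H](C)CC[C@@]12C | intermediate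
27 | 3-{[(1R,2S,4aR,8aS)-1,2,4a-trimethyl-5-methylidenedecahydronaphthalen-1-yl]methyl}-1,2,4,5-tetramethoxybenzene | C=C1CCC[C@H]2[C@](C)(Cc3c(OC)c(OC)cc(OC)c3OC)[C@@H](C)CC[C@@]12C | intermediate
28 | 3-{[(1R,2S,4aR,8aS)-1,2,4a-trimethyl-5-methylidenedecahydronaphthalen-1-yl]methyl}-2,5-dimethoxycyclohexa-2,5-diene-1,4-dione | C=C1CCC[C@H]2[C@](C)(CC3=C(OC)C(=O)C=C(OC)C3=O)[C@@H](C)CC[C@@]12C | intermediate
29 | 3-{[(1R,2S,4aR,8aS)-1,2,4a-trimethyl-5-methylidenedecahydronaphthalen-1-yl]methyl}-2-hydroxy-5-methoxycyclohexa-2,5-diene-1,4-dione | C=C1CCC[C@H]2[C@](C)(CC3=C(O)C(=O)C=C(OC)C3=O)[C@@H](C)CC[C@@]12C | target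

**Step count and risks**

Total step count: 17. Longest linear sequence: 15 steps (steps 1–6 and 9–17, from 1 to 29); the arene branch is 2 steps (7 and 8).

Steps most likely to fail:

1. Step 2 (Proposed new method). The α-methyl enone may react too slowly at the temperatures the chiral Lewis acid needs for face control. The silyl dienol ether may be consumed by Lewis-acid-induced stepwise addition, eroding endo control. Facial discrimination may be poor because the enone has no α-hydrogen to organise its binding. The fallback sets out from 2 and 3 and uses known chemistry. The racemic cycloaddition promoted by AlBr3/AlMe3 (10:1, toluene/CH2Cl2, 0 °C) should give the racemic adduct F1. Ketalisation as in step 3 gives the racemic ketal F2, and Bu4NF gives the racemic allylic alcohol F3. Esterification with (S)-2-methoxy-2-phenylacetic acid (DCC, DMAP) and chromatographic separation of the two diastereomers gives the ester F4. Methanolysis (K2CO3, MeOH) gives the enantiopure alcohol F5, and re-silylation (iPr3SiOTf, 2,6-lutidine) comes back to the route at 5.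

2. Step 10 (key step). C-silylation or incomplete O-silylation of the hindered tetrasubstituted lactone enolate may compete, and the silyl ketene acetal may be lost by hydrolysis or thermal decomposition before the strained boat transition state is passed. The fallback sets out from 16 and avoids the enolate altogether. Reduction with iBu2AlH (CH2Cl2, −78 °C) gives the lactol F6. Mesylation–elimination (MsCl, Et3N, 0 to 40 °C) gives the cyclic enol ether F7, a 1-propenyl-1H-isochromene. Thermolysis (xylene, 180 °C, sealed tube) effects the neutral Claisen rearrangement of this allyl vinyl ether through the same boat, so the same configuration at C8 and C9 is expected. It comes back to the route at aldehyde 22, so steps 11 and 12 are not needed.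

3. Step 4. Regiocontrol in the fragmentation of the primary ozonide may be incomplete, with the carbonyl oxide formed partly at C7 and the transposed ester aldehyde as the result, and the α-silyloxy aldehyde may epimerise during the basic dehydration. The fallback sets out from 5 and differentiates the two termini by an intramolecular event instead. Ozonolysis with reductive work-up (O3, CH2Cl2, −78 °C; PPh3) gives the silyloxy dialdehyde F8. Desilylation with HF·pyridine frees the C6 hydroxyl, which can close only on the distal aldehyde, giving the six-membered lactol aldehyde F9. Ag2CO3 on Celite (benzene, 80 °C) should oxidise the lactol but not the aldehyde, giving the lactone aldehyde F10. Takai–Utimoto ethylidenation (CrCl2, CH3CHI2) then comes back to the route at 10.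

Further compounds

F1 | step 2 | racemic 4 (both enantiomers) | O=C1CCC[C@H]2CC=C[C@@H](O[Si](C(C)C)(C(C)C)C(C)C)[C@@]12C.O=C1CCC[C@@H]2CC=C[C@H](O[Si](C(C)C)(C(C)C)C(C)C)[C@]12C
F2 | step 2 | racemic 5 (both enantiomers) | O1CCOC12CCC[C@H]3CC=C[C@@H](O[Si](C(C)C)(C(C)C)C(C)C)[C@@]23C.O1CCOC12CCC[C@@H]3CC=C[C@H](O[Si](C(C)C)(C(C)C)C(C)C)[C@]23C
F3 | step 2 | racemic allylic alcohol, desilylated F2 (both enantiomers) | O1CCOC12CCC[C@H]3CC=C[C@@H](O)[C@@]23C.O1CCOC12CCC[C@@H]3CC=C[C@H](O)[C@]23C
F4 | step 2 | (S)-2-methoxy-2-phenylacetate of the (4a'S,8'R,8a'S) alcohol | O1CCOC12CCC[C@H]3CC=C[C@@H](OC(=O)[C@@H](OC)c4ccccc4)[C@@]23C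
F5 | step 2 | (4a'S,8'R,8a'S)-8a'-methyl-3',4',4a',5',8',8a'-hexahydro-2'H-spiro[1,3-dioxolane-2,1'-naphthalen]-8'-ol | O1CCOC12CCC[C@H]3CC=C[C@@H](O)[C@@]23C
F6 | step 10 | lactol of 16 (3-hydroxy in place of 3-oxo) | O1CCOC12CCC[C@H]3C(Cc4c(OC)c(OC)cc(OC)c4OC)C(O)O[C@H](/C=C/C)[C@@]23C
F7 | step 10 | cyclic enol ether, (1R,4aS,8aS)-8,8-(ethylenedioxy)-8a-methyl-1-[(E)-prop-1-en-1-yl]-4-(2,3,5,6-tetramethoxybenzyl)-4a,5,6,7,8,8a-hexahydro-1H-isochromene | O1CCOC12CCC[C@H]3C(Cc4c(OC)c(OC)cc(OC)c4OC)=CO[C@H](/C=C/C)[C@@]23C
F8 | step 4 | (2S)-2-[(6S,7S)-6-methyl-7-(2-oxoethyl)-1,4-dioxaspiro[4.5]decan-6-yl]-2-(triisopropylsilyloxy)acetaldehyde | O1CCOC12CCC[C@@H](CC=O)[C@@]2(C)[C@H](O[Si](C(C)C)(C(C)C)C(C)C)C=O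
F9 | step 4 | lactol aldehyde, 8,8-(ethylenedioxy)-3-hydroxy-8a-methyloctahydro-1H-isochromene-1-carbaldehyde | O1CCOC12CCC[C@H]3CC(O)O[C@H](C=O)[C@@]23C
F10 | step 4 | lactone aldehyde, 8,8-(ethylenedioxy)-8a-methyl-3-oxooctahydro-1H-isochromene-1-carbaldehyde | O1CCOC12CCC[C@H]3CC(=O)O[C@H](C=O)[C@@]23C
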